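**Plan**

1. Numbering: ring B is O1–C2(=O)–C3–C4–C5 and ring A is C5–C6(=O)–O7–C8–C9, with the dec-9-enyl chain on C8. The enabling feature is that C4, the carbinol bearing the carboxyl, sits between spiro C5 (whose oxygen O1 is the ester oxygen of C2) and the C3 methine, so an acetate on O1 can close ring B by forming C3–C4.
2. Retrosynthetic cuts, in order: the tert-butyl ester C–O, C3–OH, C3–C4 (ring B, aldol), C5–O1 (acetoxylation), C4–C5 (Claisen condensation with an oxalate), then C5–C9 and O7–C6 of ring A, back to a malonate and the monoepoxide of dodeca-1,11-diene.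
3. Forward: ring A is built first as a γ-lactone, C5 then receives the oxalyl unit and the acetoxy group, ring B is closed onto it by the aldol, and the C3 hydroxyl and the free acid come last.
4. Stereochemistry: C8 (R) from hydrolytic kinetic resolution of the epoxide; C5 (S) from acetoxylation anti to the C8 chain; C4 (R) from the lithium-chelated aldol; C3 (R) from enolate hydroxylation anti to the C4 alkoxide.

Key step: step 7

Assumption: the (R,R)-cobalt–salen catalyst is taken as the antipode that hydrates the (S)-enantiomer of a 1-alkyloxirane and leaves the (R)-epoxide; compound 11 is drawn as the keto form although it should be largely enolised.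

**Step 1**
Reactants: 1 dodeca-1,11-diene
Product: 2 rac-2-(dec-9-en-1-yl)oxirane
Conditions: mCPBA (1 equiv), 1 (3 equiv), CH2Cl2, 0 °C → rt; excess 1 recovered by distillation
Reagents that add atoms: mCPBA (3-chloroperoxybenzoic acid), O=C(OO)c1cccc(Cl)c1
Why: Prilezhaev epoxidation in which the two remote, identical alkenes react independently, so that with the diene in excess the monoepoxide should be the main product, formed as a racemate that the next step resolves.

**Step 2**
Reactants: 2 rac-2-(dec-9-en-1-yl)oxirane
Product: 3 (2R)-2-(dec-9-en-1-yl)oxirane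
Conditions: (R,R)-[N,N′-bis(3,5-di-tert-butylsalicylidene)cyclohexane-1,2-diaminato]Co(OAc) (0.5 mol %), H2O (0.55 equiv), THF, 0 °C → rt; distillation from the diol
Reagents that add atoms: none
Why: Hydrolytic kinetic resolution by the chiral salen complex of trivalent cobalt, which hydrates the (S)-epoxide much faster than its antipode, so that the unreacted (R)-epoxide carrying the future C8 should be recovered in high enantiomeric purity.

**Step 3**
Reactants: 3 (2R)-2-(dec-9-en-1-yl)oxirane; 4 dimethyl malonate
Product: 6 methyl (3RS,5R)-5-(dec-9-en-1-yl)-2-oxooxolane-3-carboxylate, via sodium alkoxide of the malonate adduct 5 (not isolated)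
Conditions: NaOMe (1.1 equiv), 4 (1.3 equiv), MeOH, 65 °C; then 1 M HCl
Reagents that add atoms: none
Why: Malonic ester lactone synthesis, in which the malonate anion opens the epoxide by SN2 attack at the unsubstituted carbon (C5–C9 bond) and the resulting alkoxide lactonises onto one ester (O7–C6 bond); the C–O bond of the stereocentre is untouched, so C8 stays R.

**Step 4**
Reactants: 6 methyl (3RS,5R)-5-(dec-9-en-1-yl)-2-oxooxolane-3-carboxylate
Product: 8 (5R)-5-(dec-9-en-1-yl)oxolan-2-one, via lithium 2-oxooxolane-3-carboxylate 7 (not isolated)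
Conditions: LiCl (2 equiv), H2O (2 equiv), DMSO, 150 °C
Reagents that add atoms: none
Why: Krapcho dealkoxycarbonylation, in which chloride demethylates the activated ester, the β-carbonyl carboxylate loses CO2 and water protonates the lactone enolate; ring A and the remote C8 centre are unaffected and the C3 epimer mixture disappears.

**Step 5**
Reactants: 8 (5R)-5-(dec-9-en-1-yl)oxolan-2-one; 9 di-tert-butyl oxalate
Product: 11 tert-butyl 2-[(3RS,5R)-5-(dec-9-en-1-yl)-2-oxooxolan-3-yl]-2-oxoacetate, via lithium lactone enolate 10 (not isolated)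
Conditions: LiN(SiMe3)2 (2.2 equiv), THF, −78 °C; then 9 (1.2 equiv), −78 → 0 °C; 1 M HCl
Reagents that add atoms: none
Why: Crossed Claisen condensation of the lactone enolate with the non-enolisable oxalate (C4–C5 bond), driven by deprotonation of the product by the second equivalent of base; the tert-butyl ester is chosen so that the last step can free the acid without touching the lactones.

**Step 6**
Reactants: 11 tert-butyl 2-[(3RS,5R)-5-(dec-9-en-1-yl)-2-oxooxolan-3-yl]-2-oxoacetate
Product: 12 tert-butyl 2-[(3S,5R)-3-acetoxy-5-(dec-9-en-1-yl)-2-oxooxolan-3-yl]-2-oxoacetate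
Conditions: Pb(OAc)4 (1.1 equiv), CH2Cl2, 0 °C → rt
Reagents that add atoms: lead tetraacetate, CC(=O)O[Pb](OC(C)=O)(OC(C)=O)OC(C)=O
Why: α-Acetoxylation of a 1,3-dicarbonyl compound, in which the enol is metallated by tetravalent lead and an acetate ligand is transferred to carbon with loss of Pb(OAc)2 on the face of ring A opposite the alkyl chain (1,3-induction across the γ-lactone), which should set the quaternary centre, the future spiro C5, as S; the isolated terminal alkene reacts far more slowly than the enol.

**Step 7**
Reactants: 12 tert-butyl 2-[(3S,5R)-3-acetoxy-5-(dec-9-en-1-yl)-2-oxooxolan-3-yl]-2-oxoacetate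
Product: 14 tert-butyl (4R,5S,8R)-8-(dec-9-en-1-yl)-4-hydroxy-2,6-dioxo-1,7-dioxaspiro[4.4]nonane-4-carboxylate, via lithium ester enolate 13 (not isolated)
Conditions: LiN(SiMe3)2 (1.15 equiv), THF, −78 °C; AcOH, −78 °C
Reagents that add atoms: none
Why: LiN(SiMe3)2 removes a proton from the acetate methyl, the only enolisable position because C5 is quaternary and ring A has no α-hydrogen, and the enolate carbon adds to the neighbouring ketone of the α-keto ester, forming C3–C4 and, after protonation of the lithium aldolate, compound 14. The closest known reaction type is the intramolecular aldol addition of α-acyloxy ketones to β-hydroxy-γ-lactones, the first stage of the classical butenolide annulation. Ring B closes in the 5-(enolendo)-exo-trig mode, which is formally strained by the empirical ring-closure rules for carbon enolates but is the established mode for ester enolates tethered through oxygen, as in butenolide and tetronic acid closures. The new C4 centre is controlled by the rotamer about C4–C5: lithium bridging the ketone oxygen and the C6 lactone carbonyl should hold the ketone oxygen on the C6 side, and because the nucleophile is tied to O1 it can reach only one face of that rotamer, placing the C4 hydroxyl syn to C6 (4R). The step needs the enolate to choose the ketone over the C6 lactone carbonyl and the ester carbonyl; the ketone of an α-keto ester is by far the most electrophilic site and the tert-butyl group shields the ester, while the low temperature and a silylamide without β-hydrogens suppress hydride transfer, loss of ketene and retro-Claisen cleavage.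

**Step 8**
Reactants: 14 tert-butyl (4R,5S,8R)-8-(dec-9-en-1-yl)-4-hydroxy-2,6-dioxo-1,7-dioxaspiro[4.4]nonane-4-carboxylate
Product: 16 tert-butyl (3R,4R,5S,8R)-8-(dec-9-en-1-yl)-3,4-dihydroxy-2,6-dioxo-1,7-dioxaspiro[4.4]nonane-4-carboxylate, via dilithium alkoxide enolate 15 (not isolated)
Conditions: LiN(iPr)2 (2.5 equiv), THF, −78 °C; then trans-2-(phenylsulfonyl)-3-phenyloxaziridine (1.5 equiv), −78 °C; AcOH
Reagents that add atoms: trans-2-(phenylsulfonyl)-3-phenyloxaziridine, O=S(=O)(c1ccccc1)N1OC1c1ccccc1
Why: Enolate hydroxylation by an N-sulfonyloxaziridine, in which C3 is the only enolisable position once the C4 hydroxyl is deprotonated and the electrophilic oxygen should be delivered to the face of ring B opposite the C4 lithium alkoxide, as in alkylations and hydroxylations of β-alkoxide enolate dianions, giving the 3,4-trans diol (3R).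

**Step 9**
Reactants: 16 tert-butyl (3R,4R,5S,8R)-8-(dec-9-en-1-yl)-3,4-dihydroxy-2,6-dioxo-1,7-dioxaspiro[4.4]nonane-4-carboxylate
Product: 17 (3R,4R,5S,8R)-8-(dec-9-en-1-yl)-3,4-dihydroxy-2,6-dioxo-1,7-dioxaspiro[4.4]nonane-4-carboxylic acid
Conditions: CF3CO2H–CH2Cl2 (1:3), 0 °C → rt
Reagents that add atoms: none
Why: Acidolysis of the tert-butyl ester by alkyl–oxygen cleavage (AAL1) releases 2-methylpropene and the acid, while the two lactones, the hydroxyls and the monosubstituted alkene should be stable to CF3CO2H at room temperature and no stereocentre is involved.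

**Compound list**

1 | dodeca-1,11-diene | C=CCCCCCCCCC=C | starting material
2 | rac-2-(dec-9-en-1-yl)oxirane | C=CCCCCCCCCC1CO1 | intermediate
3 | (2R)-2-(dec-9-en-1-yl)oxirane | C=CCCCCCCCC[C@@H]1CO1 | intermediate
4 | dimethyl malonate | COC(=O)CC(=O)OC | starting material
5 | sodium alkoxide of dimethyl 2-[(2R)-2-hydroxydodec-11-en-1-yl]propanedioate (not isolated) | C=CCCCCCCCC[C@@H]([O-])CC(C(=O)OC)C(=O)OC.[Na+] | intermediate
6 | methyl (3RS,5R)-5-(dec-9-en-1-yl)-2-oxooxolane-3-carboxylate | C=CCCCCCCCC[C@@H]1CC(C(=O)OC)C(=O)O1 | intermediate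
7 | lithium (3RS,5R)-5-(dec-9-en-1-yl)-2-oxooxolane-3-carboxylate (not isolated) | C=CCCCCCCCC[C@@H]1CC(C(=O)[O-])C(=O)O1.[Li+] | intermediate
8 | (5R)-5-(dec-9-en-1-yl)oxolan-2-one | C=CCCCCCCCC[C@@H]1CCC(=O)O1 | intermediate
9 | di-tert-butyl oxalate | CC(C)(C)OC(=O)C(=O)OC(C)(C)C | starting material
10 | lithium (5R)-5-(dec-9-en-1-yl)-4,5-dihydrofuran-2-olate (not isolated) | C=CCCCCCCCC[C@@H]1CC=C([O-])O1.[Li+] | intermediate
11 | tert-butyl 2-[(3RS,5R)-5-(dec-9-en-1-yl)-2-oxooxolan-3-yl]-2-oxoacetate (keto form shown) | C=CCCCCCCCC[C@@H]1CC(C(=O)C(=O)OC(C)(C)C)C(=O)O1 | intermediate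
12 | tert-butyl 2-[(3S,5R)-3-acetoxy-5-(dec-9-en-1-yl)-2-oxooxolan-3-yl]-2-oxoacetate (acetoxy trans to the chain) | C=CCCCCCCCC[C@@H]1C[C@@](C(=O)C(=O)OC(C)(C)C)(OC(C)=O)C(=O)O1 | intermediate
13 | lithium 1-{[(3S,5R)-3-(2-tert-butoxy-2-oxoacetyl)-5-(dec-9-en-1-yl)-2-oxooxolan-3-yl]oxy}ethen-1-olate (not isolated) | C=CCCCCCCCC[C@@H]1C[C@@](C(=O)C(=O)OC(C)(C)C)(OC(=C)[O-])C(=O)O1.[Li+] | intermediate
14 | tert-butyl (4R,5S,8R)-8-(dec-9-en-1-yl)-4-hydroxy-2,6-dioxo-1,7-dioxaspiro[4.4]nonane-4-carboxylate | C=CCCCCCCCC[C@@H]1C[C@@]2(OC(=O)C[C@]2(O)C(=O)OC(C)(C)C)C(=O)O1 | intermediate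
15 | dilithium (4R,5S,8R)-4-(tert-butoxycarbonyl)-8-(dec-9-en-1-yl)-6-oxo-1,7-dioxaspiro[4.4]non-2-ene-2,4-diolate (not isolated) | C=CCCCCCCCC[C@@H]1C[C@@]2(OC([O-])=C[C@]2([O-])C(=O)OC(C)(C)C)C(=O)O1.[Li+].[Li+] | intermediate
16 | tert-butyl (3R,4R,5S,8R)-8-(dec-9-en-1-yl)-3,4-dihydroxy-2,6-dioxo-1,7-dioxaspiro[4.4]nonane-4-carboxylate | C=CCCCCCCCC[C@@H]1C[C@@]2(OC(=O)[C@H](O)[C@]2(O)C(=O)OC(C)(C)C)C(=O)O1 | intermediate
17 | (3R,4R,5S,8R)-8-(dec-9-en-1-yl)-3,4-dihydroxy-2,6-dioxo-1,7-dioxaspiro[4.4]nonane-4-carboxylic acid | C=CCCCCCCCC[C@@H]1C[C@@]2(OC(=O)[C@H](O)[C@]2(O)C(=O)O)C(=O)O1 | target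

**Step count**

Total: 9 steps. Longest linear sequence: 9 steps, from 1 to 17; compounds 4 and 9 enter as purchased.

**Steps most likely to fail**

Step 6. The chain on the far side of ring A may bias the two faces of the planar enol only weakly, so that acetate is transferred to both faces, and tetravalent lead may begin to attack the terminal alkene on long reaction times. The fallback introduces the oxygen under reagent control and acylates it afterwards. It sets out from 11: the sodium enolate (NaH, THF, 0 °C) is hydroxylated at −78 °C with the enantiomer of (camphorsulfonyl)oxaziridine whose own facial preference reinforces attack anti to the chain, giving the tertiary alcohol tert-butyl 2-[(3S,5R)-5-(dec-9-en-1-yl)-3-hydroxy-2-oxooxolan-3-yl]-2-oxoacetate F1. Acetylation with Ac2O, pyridine and catalytic 4-(dimethylamino)pyridine in CH2Cl2 at 0 °C comes back to the route at 12.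

Step 7. The strongly basic lithium enolate may add to the C6 lactone carbonyl and open ring A, may expel the C5 alkoxide with loss of ketene, or may meet the ketone in the unchelated rotamer and attack the other face, inverting C4. The fallback closes the same C3–C4 bond by an intramolecular Reformatsky reaction, in which a non-basic zinc enolate is generated from a halide. It sets out from 11: hydroxylation of its sodium enolate with trans-2-(phenylsulfonyl)-3-phenyloxaziridine anti to the chain gives the tertiary alcohol tert-butyl 2-[(3S,5R)-5-(dec-9-en-1-yl)-3-hydroxy-2-oxooxolan-3-yl]-2-oxoacetate F1. Bromoacetyl bromide and pyridine in CH2Cl2 at 0 °C then give the bromoacetate tert-butyl 2-[(3S,5R)-3-(2-bromoacetoxy)-5-(dec-9-en-1-yl)-2-oxooxolan-3-yl]-2-oxoacetate F2. Activated Zn dust in THF at 0 °C → rt inserts into the C–Br bond, and the zinc enolate, held by divalent zinc to the ketone and the C6 carbonyl, should add to C4 and come back to the route at 14.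

Step 8. The tert-butyl ester on the other face of C4 may shield the enolate as strongly as the lithium alkoxide does, so that oxygen transfer turns towards the 3,4-cis diol, and the lithium alkoxide may add to the sulfonimine left by the reagent. The fallback sets the C3 configuration by reduction instead. It sets out from 14: hydroxylation as in step 8 but with KN(SiMe3)2 as base, run without regard to facial selectivity, gives beside 16 its C3 epimer tert-butyl (3S,4R,5S,8R)-8-(dec-9-en-1-yl)-3,4-dihydroxy-2,6-dioxo-1,7-dioxaspiro[4.4]nonane-4-carboxylate F3. Dess–Martin periodinane in CH2Cl2 oxidises the secondary carbinol of the mixture, the tertiary C4 hydroxyl being inert, to the 3-oxo lactone tert-butyl (4S,5S,8R)-8-(dec-9-en-1-yl)-4-hydroxy-2,3,6-trioxo-1,7-dioxaspiro[4.4]nonane-4-carboxylate F4. NaBH4 in THF–MeOH at −78 °C should deliver hydride to the ketone from the face of ring B opposite the tert-butoxycarbonyl group, giving the 3,4-trans diol and coming back to the route at 16.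

**Further compounds**

F1 | step 6 | tert-butyl 2-[(3S,5R)-5-(dec-9-en-1-yl)-3-hydroxy-2-oxooxolan-3-yl]-2-oxoacetate | C=CCCCCCCCC[C@@H]1C[C@@](C(=O)C(=O)OC(C)(C)C)(O)C(=O)O1
F2 | step 7 | tert-butyl 2-[(3S,5R)-3-(2-bromoacetoxy)-5-(dec-9-en-1-yl)-2-oxooxolan-3-yl]-2-oxoacetate | C=CCCCCCCCC[C@@H]1C[C@@](C(=O)C(=O)OC(C)(C)C)(OC(=O)CBr)C(=O)O1
F3 | step 8 | tert-butyl (3S,4R,5S,8R)-8-(dec-9-en-1-yl)-3,4-dihydroxy-2,6-dioxo-1,7-dioxaspiro[4.4]nonane-4-carboxylate | C=CCCCCCCCC[C@@H]1C[C@@]2(OC(=O)[C@@H](O)[C@]2(O)C(=O)OC(C)(C)C)C(=O)O1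
F4 | step 8 | tert-butyl (4S,5S,8R)-8-(dec-9-en-1-yl)-4-hydroxy-2,3,6-trioxo-1,7-dioxaspiro[4.4]nonane-4-carboxylate | C=CCCCCCCCC[C@@H]1C[C@@]2(OC(=O)C(=O)[C@]2(O)C(=O)OC(C)(C)C)C(=O)O1
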